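## Retrosynthetic overview

- Target 13 ⇐ octa-O-benzyl dimer 12 (hydrogenolysis) ⇐ flavan-3,4-diol 9 + tetra-O-benzyl-(+)-catechin 11: the interflavan C4–C8 bond is made by Friedel–Crafts capture of the C4 cation of the upper unit, trans to its 3-OH.
- 9 ⇐ acyclic (S,Z)-allylic alcohol 7: ring C of the upper unit is closed by forming the aryl ether bond O1–C8a (palladium-catalysed etherification), and the flav-3-ene 8 so formed is osmylated in the same flask, so C3 and C4 are set from C2.
- Enabling feature: C8a of ring A lies between the oxygen-bearing C8 and C4a, exactly where isovanillin is brominated, so ring A is bought with its 7,8-dioxygenation and a halogen on C8a only (C5 stays C–H). The Z C3=C4 bond of 7 holds the C2 hydroxyl next to C8a, and C2 is a carbinol set by asymmetric alkynylation and never ionised.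
- 7 ⇐ alkyne 4 (from 2-bromoisovanillin 1) + aldehyde 5, by asymmetric alkynylation and Z-selective semihydrogenation.
- Ring order: rings A and B of the upper unit and all three rings of the lower unit come intact from 1, 5 and (+)-catechin 10; the only ring made is ring C of the upper unit (step 6).

Key step: step 6

Remark (assumption): the target is read as mesquitol-(4α→8)-catechin, (2R,3S,4S) in the upper unit (2,3-trans-3,4-trans) and (2R,3S) in the lower unit; compounds 1, 5 and 10 are taken as purchasable.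

## Route

Step 1
Reactants: 1 2-bromo-3-hydroxy-4-methoxybenzaldehyde (2-bromoisovanillin)
Product: 2 2-bromo-3,4-dihydroxybenzaldehyde
Conditions: BBr3, CH2Cl2, −78 → 0 °C; then H2O
Reagents that add atoms: none
Why: Lewis-acid aryl methyl ether cleavage (BBr3 demethylation) should free the catechol at low temperature while the aldehyde and the aryl bromide stay untouched; no stereocentre is involved.

Step 2
Reactants: 2 2-bromo-3,4-dihydroxybenzaldehyde
Product: 3 3,4-bis(benzyloxy)-2-bromobenzaldehyde
Conditions: BnBr, K2CO3, DMF, 60 °C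
Reagents that add atoms: benzyl bromide, BrCc1ccccc1
Why: Williamson ether synthesis on both phenoxides installs the benzyl groups that every later step tolerates and that the last step removes together with all others.

Step 3
Reactants: 3 3,4-bis(benzyloxy)-2-bromobenzaldehyde
Product: 4 1,2-bis(benzyloxy)-3-bromo-4-ethynylbenzene
Conditions: dimethyl (1-diazo-2-oxopropyl)phosphonate, K2CO3, MeOH/THF, 0 °C → rt
Reagents that add atoms: dimethyl (1-diazo-2-oxopropyl)phosphonate (Ohira–Bestmann reagent), COP(=O)(OC)C(=[N+]=[N-])C(C)=O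
Why: Seyferth–Gilbert homologation in its Ohira–Bestmann form should convert the non-enolisable aryl aldehyde into the terminal alkyne under carbonate/methanol, which leaves the aryl bromide and the benzyl ethers intact.

Step 4
Reactants: 4 1,2-bis(benzyloxy)-3-bromo-4-ethynylbenzene; 5 3,4-bis(benzyloxy)benzaldehyde
Product: 6 (R)-1-[3,4-bis(benzyloxy)phenyl]-3-[3,4-bis(benzyloxy)-2-bromophenyl]prop-2-yn-1-ol
Conditions: ZnMe2, ProPhenol ligand (20 mol %, the antipode that gives the R carbinol), Ph3P=O, toluene, 4 °C; aq NH4Cl work-up; excess 4 recovered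
Reagents that add atoms: none
Why: Catalytic asymmetric alkynylation of an aromatic aldehyde (alkynylzinc addition in a chiral dinuclear zinc pocket) should select one enantioface of 5 and so set the only stereocentre brought into the upper unit, the future C2, as R.

Step 5
Reactants: 6 (R)-1-[3,4-bis(benzyloxy)phenyl]-3-[3,4-bis(benzyloxy)-2-bromophenyl]prop-2-yn-1-ol
Product: 7 (1S,2Z)-1-[3,4-bis(benzyloxy)phenyl]-3-[3,4-bis(benzyloxy)-2-bromophenyl]prop-2-en-1-ol
Conditions: H2 (1 atm), Pd/CaCO3 poisoned with Pb(OAc)2 (Lindlar catalyst), quinoline, EtOAc, rt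
Reagents that add atoms: none
Why: Lindlar semihydrogenation delivers H2 syn on the poisoned palladium surface and should give the Z alkene that brings O1 next to C8a, without touching the aryl bromide, the benzyl ethers or the carbinol centre (the descriptor changes from R to S only because the alkene carbon now ranks below the aryl group).

Step 6
Reactants: 7 (1S,2Z)-1-[3,4-bis(benzyloxy)phenyl]-3-[3,4-bis(benzyloxy)-2-bromophenyl]prop-2-en-1-ol
Product: 9 (2R,3S,4S)-7,8-bis(benzyloxy)-2-[3,4-bis(benzyloxy)phenyl]chromane-3,4-diol (2,3-trans-3,4-cis), via flav-3-ene 8 (not isolated)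
Conditions: (a) Pd2(dba)3 (2.5 mol %), RockPhos (6 mol %), Cs2CO3, toluene, 50 °C; (b) filtration through Celite under Ar, then OsO4 (2 mol %), NMO, acetone/H2O, 0 °C
Reagents that add atoms: N-methylmorpholine N-oxide, C[N+]1([O-])CCOCC1; water, O
Why: Stage (a) is a Buchwald–Hartwig-type intramolecular etherification in which zerovalent palladium inserts into the C8a–Br bond, the caesium alkoxide of the C2 carbinol replaces bromide on divalent palladium and C–O reductive elimination forms O1–C8a; stage (b) is an Upjohn dihydroxylation in which osmium tetroxide adds across C3=C4 of flav-3-ene 8 and NMO turns the catalyst over. The closest known reaction types are the palladium/bulky biarylphosphine cyclisation of secondary alcohols carrying a 2-bromoaryl group to chromans, which leaves the carbinol configuration intact, and the cis-hydroxylation of flav-3-enes to 2,3-trans-3,4-cis-flavan-3,4-diols. Ring C (O1, C2, C3, C4, C4a, C8a) is closed by C(sp2)–O reductive elimination from a seven-membered aryl(alkoxo)palladacycle, the Z C3=C4 bond acting as a rigid clamp that holds O1 beside C8a. C2 is not touched because its C–O bond is never broken, and it controls the two new stereocentres: osmium tetroxide should add to the face of the nearly planar chromene opposite to the C2 aryl group, giving 3S,4S. The operation needs site selectivity on ring A and chemoselectivity at palladium: only C8a carries a halogen, so C5, the position an oxidative or electrophilic closure would prefer, cannot react, and the bulky electron-rich phosphine together with the six-membered closure should favour reductive elimination over β-hydride elimination of the doubly activated alkoxide. The two stages are run in one flask because 8 is an acid- and air-sensitive electron-rich chromene; the phosphine and dba that remain are consumed by a small excess of NMO.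

Step 7
Reactants: 10 (+)-catechin
Product: 11 (2R,3S)-5,7-bis(benzyloxy)-2-[3,4-bis(benzyloxy)phenyl]chroman-3-ol (5,7,3',4'-tetra-O-benzyl-(+)-catechin)
Conditions: BnBr, K2CO3, DMF, −10 °C → rt, Ar
Reagents that add atoms: benzyl bromide, BrCc1ccccc1
Why: Williamson ether synthesis under carbonate should benzylate the four phenols selectively over the much less acidic secondary 3-OH and leave C2 and C3 unchanged.

Step 8
Reactants: 9 (2R,3S,4S)-7,8-bis(benzyloxy)-2-[3,4-bis(benzyloxy)phenyl]chromane-3,4-diol; 11 5,7,3',4'-tetra-O-benzyl-(+)-catechin (3 equiv)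
Product: 12 (2R,3S,4S)-7,8-bis(benzyloxy)-2-[3,4-bis(benzyloxy)phenyl]-4-{(2R,3S)-5,7-bis(benzyloxy)-2-[3,4-bis(benzyloxy)phenyl]-3-hydroxychroman-8-yl}chroman-3-ol (octa-O-benzyl mesquitol-(4α→8)-catechin)
Conditions: TMSOTf (20 mol %), 4 Å molecular sieves, CH2Cl2, −78 → −40 °C; excess 11 recovered
Reagents that add atoms: none
Why: Lewis-acid-promoted Friedel–Crafts interflavan coupling: the benzylic C4–OH of 9 leaves as water to give a cation stabilised by the para 7-benzyloxy group and O1, which the most nucleophilic position C8 of 11 should attack anti to the C3 hydroxyl, giving the 4α (3,4-trans, 4S) C4–C8 bond, while the excess of 11 suppresses oligomerisation.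

Step 9
Reactants: 12 octa-O-benzyl mesquitol-(4α→8)-catechin
Product: 13 (2R,3S,4S)-2-(3,4-dihydroxyphenyl)-4-[(2R,3S)-2-(3,4-dihydroxyphenyl)-3,5,7-trihydroxychroman-8-yl]chromane-3,7,8-triol (CNP0231186.1)
Conditions: H2 (1 atm), Pd(OH)2/C, THF/MeOH/H2O, rt
Reagents that add atoms: none
Why: Catalytic hydrogenolysis should cleave all eight benzyl ethers without affecting the interflavan C–C bond, the two pyran rings or any of the five stereocentres.

## Compound list

1 | 2-bromo-3-hydroxy-4-methoxybenzaldehyde | O=Cc1ccc(OC)c(O)c1Br | starting material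
2 | 2-bromo-3,4-dihydroxybenzaldehyde | O=Cc1ccc(O)c(O)c1Br | intermediate
3 | 3,4-bis(benzyloxy)-2-bromobenzaldehyde | O=Cc1ccc(OCc2ccccc2)c(OCc2ccccc2)c1Br | intermediate
4 | 1,2-bis(benzyloxy)-3-bromo-4-ethynylbenzene | C#Cc1ccc(OCc2ccccc2)c(OCc2ccccc2)c1Br | intermediate
5 | 3,4-bis(benzyloxy)benzaldehyde | O=Cc1ccc(OCc2ccccc2)c(OCc2ccccc2)c1 | starting material
6 | (R)-1-[3,4-bis(benzyloxy)phenyl]-3-[3,4-bis(benzyloxy)-2-bromophenyl]prop-2-yn-1-ol | O[C@H](c1ccc(OCc2ccccc2)c(OCc2ccccc2)c1)C#Cc1ccc(OCc2ccccc2)c(OCc2ccccc2)c1Br | intermediate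
7 | (1S,2Z)-1-[3,4-bis(benzyloxy)phenyl]-3-[3,4-bis(benzyloxy)-2-bromophenyl]prop-2-en-1-ol | O[C@H](c1ccc(OCc2ccccc2)c(OCc2ccccc2)c1)/C=C\c1ccc(OCc2ccccc2)c(OCc2ccccc2)c1Br | intermediate
8 | (S)-7,8-bis(benzyloxy)-2-[3,4-bis(benzyloxy)phenyl]-2H-chromene (flav-3-ene) | C(c1ccccc1)Oc1ccc(cc1OCc1ccccc1)[C@H]1Oc2c(ccc(OCc3ccccc3)c2OCc2ccccc2)C=C1 | intermediate (not isolated)
9 | (2R,3S,4S)-7,8-bis(benzyloxy)-2-[3,4-bis(benzyloxy)phenyl]chromane-3,4-diol | C(c1ccccc1)Oc1ccc(cc1OCc1ccccc1)[C@H]1Oc2c(ccc(OCc3ccccc3)c2OCc2ccccc2)[C@H](O)[C@@H]1O | intermediate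
10 | (+)-catechin, (2R,3S)-2-(3,4-dihydroxyphenyl)chromane-3,5,7-triol | O[C@H]1Cc2c(O)cc(O)cc2O[C@@H]1c1ccc(O)c(O)c1 | starting material
11 | (2R,3S)-5,7-bis(benzyloxy)-2-[3,4-bis(benzyloxy)phenyl]chroman-3-ol | O[C@H]1Cc2c(OCc3ccccc3)cc(OCc3ccccc3)cc2O[C@@H]1c1ccc(OCc2ccccc2)c(OCc2ccccc2)c1 | intermediate
12 | octa-O-benzyl mesquitol-(4α→8)-catechin, (2R,3S,4S) upper unit and (2R,3S) lower unit | C(c1ccccc1)Oc1ccc([C@H]2Oc3c(ccc(OCc4ccccc4)c3OCc3ccccc3)[C@@H](c3c(OCc4ccccc4)cc(OCc4ccccc4)c4c3O[C@H](c3ccc(OCc5ccccc5)c(OCc5ccccc5)c3)[C@@H](O)C4)[C@@H]2O)cc1OCc1ccccc1 | intermediate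
13 | (2R,3S,4S)-2-(3,4-dihydroxyphenyl)-4-[(2R,3S)-2-(3,4-dihydroxyphenyl)-3,5,7-trihydroxychroman-8-yl]chromane-3,7,8-triol | Oc1ccc([C@H]2Oc3c(ccc(O)c3O)[C@@H](c3c(O)cc(O)c4c3O[C@H](c3ccc(O)c(O)c3)[C@@H](O)C4)[C@@H]2O)cc1O | target

## Summary and risks

Total step count: 9. Longest linear sequence: 8 steps (steps 1–6, 8, 9); step 7 is a one-step side branch.

Steps most likely to fail, riskiest first:

**Step 6.** The doubly activated (benzylic and allylic) alkoxide of 7 may undergo β-hydride elimination on palladium or base-induced redox isomerisation to the saturated ketone, or the Z alkene may isomerise before the C–O bond forms; oxidative addition at the hindered, electron-rich C–Br bond may also be slow. The fallback takes the alkene out of play before the ring is closed and sets out from 7. Silylation (TBSCl, imidazole, DMF) gives the (S,Z)-tert-butyldimethylsilyl ether of 7, F1. Osmium tetroxide/NMO should then dihydroxylate the Z alkene anti to the allylic silyloxy group (the usual erythro preference next to an allylic oxygen) to give (1S,2S,3R)-1-[3,4-bis(benzyloxy)-2-bromophenyl]-3-[3,4-bis(benzyloxy)phenyl]-3-[(tert-butyldimethylsilyl)oxy]propane-1,2-diol, F2. The only free diol is tied up with 2,2-dimethoxypropane/PPTS as the cis-dioxolane, the 1,2-O-isopropylidene acetal of F2, F3, and Bu4NF frees the benzylic carbinol, desilylated F3, F4. An Ullmann-type copper-catalysed intramolecular etherification (CuI, 3,4,7,8-tetramethyl-1,10-phenanthroline, Cs2CO3, toluene, 100 °C) then closes ring C from a plain benzylic alkoxide that the dioxolane holds cis to the bromoarene, giving the 3,4-O-isopropylidene acetal of diol 9, F5. Aqueous acetic acid returns 9, and the route continues with step 8.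

**Step 8.** The cation may be captured at C6 of 11 or from the face cis to the 3-OH, the electron-rich ring A of 9 or of 12 may compete as nucleophile (oligomers), and the free 3-OH next to the cation may trigger a hydride shift to the flavan-3-one.

**Step 4.** The electron-rich aldehyde and the ortho-brominated arylalkyne may give insufficient enantioselectivity in the zinc-catalysed addition. The fallback sets the stereocentre by reduction instead of addition and sets out from 4 and 5. Deprotonation of 4 with LiN(SiMe3)2 (no bromine–lithium exchange) and addition to 5 gives racemic 1-[3,4-bis(benzyloxy)phenyl]-3-[3,4-bis(benzyloxy)-2-bromophenyl]prop-2-yn-1-ol, F6. MnO2 oxidises it to 1-[3,4-bis(benzyloxy)phenyl]-3-[3,4-bis(benzyloxy)-2-bromophenyl]prop-2-yn-1-one, F7. Corey–Bakshi–Shibata reduction (oxazaborolidine, BH3·SMe2, catalyst antipode chosen for the R alcohol; the aryl group acts as the large and the alkynyl as the small substituent) returns 6.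

Further compounds
F1 | step 6 | (S,Z)-tert-butyl{[1-(3,4-bis(benzyloxy)phenyl)-3-(3,4-bis(benzyloxy)-2-bromophenyl)prop-2-en-1-yl]oxy}dimethylsilane | CC(C)(C)[Si](C)(C)O[C@H](c1ccc(OCc2ccccc2)c(OCc2ccccc2)c1)/C=C\c1ccc(OCc2ccccc2)c(OCc2ccccc2)c1Br
F2 | step 6 | (1S,2S,3R)-1-[3,4-bis(benzyloxy)-2-bromophenyl]-3-[3,4-bis(benzyloxy)phenyl]-3-[(tert-butyldimethylsilyl)oxy]propane-1,2-diol | CC(C)(C)[Si](C)(C)O[C@H](c1ccc(OCc2ccccc2)c(OCc2ccccc2)c1)[C@@H](O)[C@@H](O)c1ccc(OCc2ccccc2)c(OCc2ccccc2)c1Br
F3 | step 6 | 1,2-O-isopropylidene acetal of F2 (cis-4,5-disubstituted 2,2-dimethyl-1,3-dioxolane) | CC(C)(C)[Si](C)(C)O[C@H](c1ccc(OCc2ccccc2)c(OCc2ccccc2)c1)[C@H]1OC(C)(C)O[C@H]1c1ccc(OCc2ccccc2)c(OCc2ccccc2)c1Br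
F4 | step 6 | desilylated F3, (R)-configured benzylic carbinol | O[C@H](c1ccc(OCc2ccccc2)c(OCc2ccccc2)c1)[C@H]1OC(C)(C)O[C@H]1c1ccc(OCc2ccccc2)c(OCc2ccccc2)c1Br
F5 | step 6 | 3,4-O-isopropylidene acetal of diol 9 | C(c1ccccc1)Oc1ccc(cc1OCc1ccccc1)[C@H]1Oc2c(ccc(OCc3ccccc3)c2OCc2ccccc2)[C@@H]2OC(C)(C)O[C@H]12
F6 | step 4 | racemic 1-[3,4-bis(benzyloxy)phenyl]-3-[3,4-bis(benzyloxy)-2-bromophenyl]prop-2-yn-1-ol | OC(c1ccc(OCc2ccccc2)c(OCc2ccccc2)c1)C#Cc1ccc(OCc2ccccc2)c(OCc2ccccc2)c1Br
F7 | step 4 | 1-[3,4-bis(benzyloxy)phenyl]-3-[3,4-bis(benzyloxy)-2-bromophenyl]prop-2-yn-1-one | O=C(c1ccc(OCc2ccccc2)c(OCc2ccccc2)c1)C#Cc1ccc(OCc2ccccc2)c(OCc2ccccc2)c1Br
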